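(The readings are simulated for an exercise; the scatter is artificial.)

- reaction order in [starting material] at the outset, round the charge of the beta run, defined at two percent of the starting material turned into product (one fixed amount of product, the same in the runs compared)
- reaction order in [partner] at the outset, round the charge of the beta run, defined at two percent of the starting material turned into product
- product in the alpha run at 7.7 min, as a share of the starting material charged
- which of these the readings show (two substrates go astray together / the product speeds the reaction / the two partners rest in a complex / nothing beyond the main steps / the second partner is lost by itself)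

| flask | starting material | partner | product | time |
|---|---|---|---|---|
| beta | 250 mM | 750 mM |  |  |
| gamma | 100 mM | 600 mM |  |  |
| zeta | 380 mM | 750 mM |  |  |
| eta | 250 mM | 750 mM | 120 mM |  |
| alpha | 610 mM | 750 mM |  | 7.7 min |

| beta run: time / min | beta run: [product] / mM | gamma run: time / min | gamma run: [product] / mM | zeta run: time / min | zeta run: [product] / mM | eta run: time / min | eta run: [product] / mM |
|---|---|---|---|---|---|---|---|
| 0.28 | 4 | 0.28 | 0 | 0.28 | 1 | 0.28 | 123 |
| 0.84 | 10 | 0.84 | 7 | 0.84 | 13 | 0.84 | 135 |
| 1.6 | 36 | 1.6 | 6 | 1.6 | 41 | 1.6 | 148 |
| 2.5 | 45 | 2.5 | 27 | 2.5 | 65 | 2.5 | 168 |
| 3.6 | 57 | 3.6 | 17 | 3.6 | 86 | 3.6 | 180 |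
| 4.9 | 65 | 4.9 | 26 | 4.9 | 99 | 4.9 | 192 |
| 6.2 | 72 | 6.2 | 36 | 6.2 | 103 | 6.2 | 195 |
| 7.7 | 80 | 7.7 | 30 | 7.7 | 104 | 7.7 | 199 |

(each reading ± 4 mM)

- Overall: starting material + partner -> product.
- Constant volume, constant temperature.
- "The second partner" is partner.
- An order is taken over about fifteen percent of the charge, up and down.

1. I began with an easy reading of the zeta run. Its last reading was 104 mM of product, from a charge of 380 mM of starting material and 750 mM of partner.

2. Two numbers then seemed not to go together. From the beta run to the zeta run, at the same partner charge of 750 mM, the starting material rose by a factor of 1.52, but the product at 7.7 min rose by a factor of 1.30, which is less.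

3. Added product did not account for the gap. The eta run, charged like the beta run but with 120 mM of product, gained 79.0 mM by 7.7 min, and the beta run gained 80 mM.

4. So I stopped expecting proportion and measured the departure from it. I took the power to which the ratio of starting-material charges must be raised to give the ratio of product at 7.7 min, with the partner charge held fixed, and called it the charge exponent. It is an apparent order, read from two readings that carry their scatter: 0.627. It clears up the puzzle as a description, since the share turned fell from 32.0 % in the beta run to 27.4 % in the zeta run.

5. The alpha run has the same partner charge, 750 mM, and is read at the same time, so I stretched the exponent up from the zeta charge to 610 mM. My reckoning gave 140 mM, a share of 22.9 %.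

6. The forecast gave orders of 0.9 and 1, a share of 21 % and the verdict "two substrates go astray together", reading the falling yields as “starting material being wasted second order in itself”.

7. The alpha run gave 24.2 % at 7.7 min, which is 148 mM of product against my 140 mM. The order at the outset came to 0.66 in [starting material] and 0.59 in [partner]. The readings show this: the second partner is lost by itself.

    starting material ⇌ intermediate + by-product (0.4290 min⁻¹, 1.026 M⁻¹ min⁻¹)
    intermediate + partner → product (0.6840 M⁻¹ min⁻¹)
    partner → lost reagent (0.4392 min⁻¹)

Put to a different reading, the early rate, the charge exponent turns the zeta-to-beta charge ratio into a rate ratio of 1.30, and the rate of the zeta run over that of the beta run, both where the same amount of product had been made, was 1.3.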